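**Strategy.** Ring A (C1 = CMe2, C2, C3 = CHOAc, C4, C5 = C–CH3, C6 = C–alkynyl) is cut into two three-carbon pieces, C6–C1–C2 and C3–C4–C5. The key step joins them in one flask. A TADDOLate-controlled addition of a neopentyl organotitanium (C2) to the aldehyde carbon C3 of a masked 3-oxobutanal sets the carbinol centre. Acidic unmasking and piperidinium acetate then close C5=C6 by aldol condensation. The step exploits that C3 lies 1,3 to the methyl-bearing C5 (a latent β-keto aldehyde) and that the alkyne carbon on C6 can start as a formyl group. The precursors are an acyclic bromo enol ether and a ketal aldehyde. The resulting hydroxy enal serves both end rings.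

Key step: step 4

Remark: enol ether 3 and compounds 6–8 are E/Z mixtures at the enol ether (E drawn); this geometry is lost on hydrolysis in step 4.
Remark: (R,R)-TADDOL is assumed to direct the alkyl group to the same aldehyde face as in its established alkyl additions, which corresponds to (S)-8 and (R)-10.

Step 1
Reactants: 1 3-bromo-2,2-dimethylpropan-1-ol
Product: 2 3-bromo-2,2-dimethylpropanal
Conditions: TEMPO (10 mol%), PhI(OAc)2, CH2Cl2, rt
Reagents that add atoms: none
Why: TEMPO/PhI(OAc)2 oxidation stops at the aldehyde, which has no α-hydrogen and so can neither enolise nor lose HBr.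

Step 2
Reactants: 2 3-bromo-2,2-dimethylpropanal
Product: 3 4-bromo-1-methoxy-3,3-dimethylbut-1-ene
Conditions: Ph3P(CH2OMe)Cl, KOt-Bu, THF, 0 °C to rt
Reagents that add atoms: (methoxymethyl)triphenylphosphonium chloride, [Cl-].COC[P+](c1ccccc1)(c1ccccc1)c1ccccc1
Why: Wittig methoxymethylenation should turn the aldehyde into an enol ether, a latent CH2–CHO arm that tolerates organometallic chemistry; the neopentyl bromide is inert to the ylide.

Step 3
Reactants: 4 ethyl 2-(2-methyl-1,3-dioxolan-2-yl)acetate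
Product: 5 2-(2-methyl-1,3-dioxolan-2-yl)acetaldehyde
Conditions: i-Bu2AlH (1.05 equiv), CH2Cl2, −78 °C
Reagents that add atoms: none
Why: Partial ester reduction through the stable tetrahedral aluminate at −78 °C should give the aldehyde with the ketal untouched.

Step 4
Reactants: 3 4-bromo-1-methoxy-3,3-dimethylbut-1-ene; 5 2-(2-methyl-1,3-dioxolan-2-yl)acetaldehyde
Product: 10 (4R)-4-hydroxy-2,6,6-trimethylcyclohex-1-ene-1-carbaldehyde, via Grignard reagent 6 (not isolated), via alkyltitanium reagent 7 (not isolated), via adduct alcohol 8 (not isolated), via keto aldehyde 9 (not isolated)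
Conditions: Mg, THF, 40 °C; ClTi(Oi-Pr)3, −78 °C; 5, (R,R)-TADDOL (20 mol%), Ti(Oi-Pr)4 (25 mol%), toluene, −78 to −25 °C; then AcOH/H2O/THF, 45 °C; then piperidine (30 mol%), 60 °C; one flask
Reagents that add atoms: water, O
Why: The neopentyl Grignard 6 is transmetalated to the alkyltitanium 7, which adds to aldehyde 5 inside the chiral TADDOLate–titanium complex and forms the C2–C3 bond (8); aqueous acetic acid then hydrolyses enol ether and dioxolane to keto aldehyde 9, whose piperidine enamine at the aldehyde α-carbon (C6) attacks the methyl ketone (C5) and dehydrates to the conjugated enal, forming C5=C6. The closest known reaction types are the titanium TADDOLate-mediated enantioselective alkyl addition to aldehydes and the amine-salt-catalysed intramolecular aldol condensation of keto aldehydes to cycloalkene carbaldehydes, here run together as a formal [3+3] annulation. The ring closes in a 6-(enolexo)-exo-trig mode. The only new stereocentre, the carbinol carbon C3, is set by reagent control from (R,R)-TADDOL. The step needs the aldehyde enamine to attack the ketone rather than the ketone enamine to attack the aldehyde; faster enamine formation at the aldehyde and the irreversible dehydration to the tetrasubstituted conjugated enal should secure this. The C3 hydroxyl is tied up as the six-membered lactol of 9, which should hold back β-elimination.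

Step 5
Reactants: 10 (4R)-4-hydroxy-2,6,6-trimethylcyclohex-1-ene-1-carbaldehyde
Product: 11 (1R)-4-ethynyl-3,5,5-trimethylcyclohex-3-en-1-ol
Conditions: TMSCHN2 (2.2 equiv), n-BuLi (2.2 equiv), THF, −78 °C to rt
Reagents that add atoms: (trimethylsilyl)diazomethane, C[Si](C)(C)C=[N+]=[N-]
Why: Colvin rearrangement (addition of lithiated silyldiazomethane, loss of silanolate, 1,2-shift in the alkylidene carbene) should convert the hindered enal into the enyne without methoxide present, leaving C3 untouched.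

Step 6
Reactants: 11 (1R)-4-ethynyl-3,5,5-trimethylcyclohex-3-en-1-ol; 12 ethyl but-2-ynoate
Product: 13 ethyl (2E)-5-[(4R)-4-hydroxy-2,6,6-trimethylcyclohex-1-en-1-yl]-3-methylpent-2-en-4-ynoate
Conditions: Pd(OAc)2 (3 mol%), tris(2,6-dimethoxyphenyl)phosphine (3 mol%), THF, rt
Reagents that add atoms: none
Why: Palladium-catalysed hydroalkynylation adds the alkynyl C–H syn across the ynoate with the alkynyl group at the β-carbon, which should give the (E)-enynoate with the alkyne trans to the ester.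

Step 7
Reactants: 13 ethyl (2E)-5-[(4R)-4-hydroxy-2,6,6-trimethylcyclohex-1-en-1-yl]-3-methylpent-2-en-4-ynoate
Product: 14 (2E)-5-[(4R)-4-hydroxy-2,6,6-trimethylcyclohex-1-en-1-yl]-3-methylpent-2-en-4-yn-1-ol
Conditions: i-Bu2AlH (3.5 equiv), CH2Cl2, −78 to 0 °C
Reagents that add atoms: none
Why: 1,2-Reduction of the conjugated ester by the aluminium hydride should give the allylic alcohol without touching the enyne.

Step 8
Reactants: 14 (2E)-5-[(4R)-4-hydroxy-2,6,6-trimethylcyclohex-1-en-1-yl]-3-methylpent-2-en-4-yn-1-ol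
Product: 15 (2E)-5-[(4R)-4-hydroxy-2,6,6-trimethylcyclohex-1-en-1-yl]-3-methylpent-2-en-4-ynal
Conditions: MnO2 (activated, excess), CH2Cl2, rt
Reagents that add atoms: none
Why: MnO2 oxidises only the allylic primary alcohol; the homoallylic ring alcohol should remain.

Step 9
Reactants: 15 (2E)-5-[(4R)-4-hydroxy-2,6,6-trimethylcyclohex-1-en-1-yl]-3-methylpent-2-en-4-ynal
Product: 16 (1R)-3,5,5-trimethyl-4-[(3E)-3-methyl-5-oxopent-3-en-1-yn-1-yl]cyclohex-3-en-1-yl acetate
Conditions: Ac2O, pyridine, DMAP (5 mol%), CH2Cl2, 0 °C to rt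
Reagents that add atoms: acetic anhydride, CC(=O)OC(C)=O
Why: DMAP-catalysed acylation installs the acetate of the target on the only hydroxyl present, with retention at C3.

Step 10
Reactants: 16 (1R)-3,5,5-trimethyl-4-[(3E)-3-methyl-5-oxopent-3-en-1-yn-1-yl]cyclohex-3-en-1-yl acetate
Product: 17 (1R)-4-[(3E,5E)-6-iodo-3-methylhexa-3,5-dien-1-yn-1-yl]-3,5,5-trimethylcyclohex-3-en-1-yl acetate
Conditions: CrCl2, CHI3, THF/dioxane, 0 °C to rt, dark
Reagents that add atoms: iodoform, IC(I)I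
Why: Takai iodo-olefination through the geminal dichromium reagent should give the (E)-vinyl iodide; acetate and enyne are inert to CrCl2.

Step 11
Reactants: 10 (4R)-4-hydroxy-2,6,6-trimethylcyclohex-1-ene-1-carbaldehyde
Product: 18 (1R)-4-(hydroxymethyl)-3,5,5-trimethylcyclohex-3-en-1-ol
Conditions: NaBH4, MeOH, 0 °C
Reagents that add atoms: none
Why: Borohydride 1,2-reduction of the hindered enal should give the allylic alcohol needed for directed epoxidation.

Step 12
Reactants: 18 (1R)-4-(hydroxymethyl)-3,5,5-trimethylcyclohex-3-en-1-ol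
Product: 19 (1R,3S,6R)-6-(hydroxymethyl)-1,5,5-trimethyl-7-oxabicyclo[4.1.0]heptan-3-ol
Conditions: Ti(Oi-Pr)4 (30 mol%), D-(−)-diethyl tartrate (36 mol%), t-BuOOH, 4 Å MS, CH2Cl2, −20 °C
Reagents that add atoms: tert-butyl hydroperoxide, CC(C)(C)OO
Why: Sharpless asymmetric epoxidation of the allylic alcohol; the D-tartrate complex should deliver oxygen to the ring face anti to the C3 hydroxyl, setting both epoxide carbons (C5, C6) by reagent control.

Step 13
Reactants: 19 (1R,3S,6R)-6-(hydroxymethyl)-1,5,5-trimethyl-7-oxabicyclo[4.1.0]heptan-3-ol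
Product: 20 (1S,4S,6R)-4-hydroxy-2,2,6-trimethyl-7-oxabicyclo[4.1.0]heptane-1-carbaldehyde
Conditions: TEMPO (10 mol%), PhI(OAc)2, CH2Cl2, rt
Reagents that add atoms: none
Why: The oxoammonium oxidation is selective for the primary over the secondary alcohol, and the α-quaternary epoxy aldehyde cannot epimerise.

Step 14
Reactants: 20 (1S,4S,6R)-4-hydroxy-2,2,6-trimethyl-7-oxabicyclo[4.1.0]heptane-1-carbaldehyde
Product: 21 (1R,3S,6R)-6-ethynyl-1,5,5-trimethyl-7-oxabicyclo[4.1.0]heptan-3-ol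
Conditions: dimethyl (1-diazo-2-oxopropyl)phosphonate, K2CO3, MeOH, 0 °C to rt
Reagents that add atoms: dimethyl (1-diazo-2-oxopropyl)phosphonate, COP(=O)(OC)C(=[N+]=[N-])C(C)=O
Why: Seyferth–Gilbert homologation with the Ohira–Bestmann reagent under mild carbonate conditions should give the terminal alkyne with epoxide and free hydroxyl intact.

Step 15
Reactants: 21 (1R,3S,6R)-6-ethynyl-1,5,5-trimethyl-7-oxabicyclo[4.1.0]heptan-3-ol
Product: 22 (1R,3S,6S)-1,5,5-trimethyl-6-[(E)-2-(tributylstannyl)ethenyl]-7-oxabicyclo[4.1.0]heptan-3-ol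
Conditions: Bu3SnH, PdCl2(PPh3)2 (2 mol%), THF, 0 °C
Reagents that add atoms: tributyltin hydride, CCCC[SnH](CCCC)CCCC
Why: Palladium-catalysed syn-hydrostannylation should place tin on the terminal carbon, away from the fully substituted epoxide carbon, giving the (E)-vinylstannane.

Step 16
Reactants: 23 propiolic acid
Product: 24 (E)-2,3-dibromoprop-2-enoic acid
Conditions: Br2, CH2Cl2, 0 °C to rt, dark
Reagents that add atoms: bromine, BrBr
Why: Anti addition of bromine to the alkyne should give the (E)-dibromide, whose β-bromine is cis to the carboxyl group as the later lactonisation requires.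

Step 17
Reactants: 25 (E)-3-methylpent-2-en-4-yn-1-ol
Product: 26 (E)-3-methylpent-2-en-4-ynal
Conditions: MnO2 (activated, excess), CH2Cl2, rt; solution used directly
Reagents that add atoms: none
Why: Allylic oxidation with MnO2 should give the volatile enynal without isomerising the double bond.

Step 18
Reactants: 26 (E)-3-methylpent-2-en-4-ynal
Product: 27 4,4,5,5-tetramethyl-2-[(1E,3E)-4-methylhexa-1,3-dien-5-yn-1-yl]-1,3,2-dioxaborolane
Conditions: Cl2CHB(pin), CrCl2, LiI, THF, rt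
Reagents that add atoms: 2-(dichloromethyl)-4,4,5,5-tetramethyl-1,3,2-dioxaborolane, ClC(Cl)B1OC(C)(C)C(C)(C)O1
Why: Takai–Utimoto boryl olefination should give the (E)-alkenyl boronate; the terminal alkyne is inert to CrCl2.

Step 19
Reactants: 24 (E)-2,3-dibromoprop-2-enoic acid; 27 4,4,5,5-tetramethyl-2-[(1E,3E)-4-methylhexa-1,3-dien-5-yn-1-yl]-1,3,2-dioxaborolane
Product: 29 (5Z)-3-bromo-5-[(2E,4E)-2-methyl-5-(4,4,5,5-tetramethyl-1,3,2-dioxaborolan-2-yl)penta-2,4-dien-1-ylidene]furan-2(5H)-one, via bromoenynoic acid 28 (not isolated)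
Conditions: Pd(PPh3)4 (5 mol%), CuI (10 mol%), Et3N, MeCN, rt
Reagents that add atoms: none
Why: Sonogashira coupling should occur at the more reactive β C–Br bond, and the cis carboxylate then adds anti across the alkyne in a 5-exo-dig lactonisation, which should give the (Z)-γ-ylidene butenolide; the boronate is inert without aqueous base.

Step 20
Reactants: 29 (5Z)-3-bromo-5-[(2E,4E)-2-methyl-5-(4,4,5,5-tetramethyl-1,3,2-dioxaborolan-2-yl)penta-2,4-dien-1-ylidene]furan-2(5H)-one; 22 (1R,3S,6S)-1,5,5-trimethyl-6-[(E)-2-(tributylstannyl)ethenyl]-7-oxabicyclo[4.1.0]heptan-3-ol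
Product: 30 (5Z)-3-[(E)-2-[(1S,4S,6R)-4-hydroxy-2,2,6-trimethyl-7-oxabicyclo[4.1.0]heptan-1-yl]ethenyl]-5-[(2E,4E)-2-methyl-5-(4,4,5,5-tetramethyl-1,3,2-dioxaborolan-2-yl)penta-2,4-dien-1-ylidene]furan-2(5H)-one
Conditions: Pd2(dba)3 (5 mol%), AsPh3 (20 mol%), NMP, 40 °C, dark
Reagents that add atoms: none
Why: Stille coupling at the α-bromo butenolide under neutral, base-free conditions should retain both alkene geometries and leave the pinacol boronate, epoxide and free hydroxyl untouched.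

Step 21
Reactants: 30 (the boronate of step 20); 17 (1R)-4-[(3E,5E)-6-iodo-3-methylhexa-3,5-dien-1-yn-1-yl]-3,5,5-trimethylcyclohex-3-en-1-yl acetate
Product: 31 pyrrhoxanthin, (3S,5R,6S,3'R)
Conditions: PdCl2(dppf) (10 mol%), K3PO4 (aq.), THF, rt, degassed, dark
Reagents that add atoms: none
Why: Suzuki–Miyaura coupling of the (E)-alkenyl boronate with the (E)-alkenyl iodide proceeds with retention at both partners and should complete the all-E pentaene at room temperature with mild phosphate base.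

**Compound list**

1 | 3-bromo-2,2-dimethylpropan-1-ol | OCC(C)(C)CBr | starting material
2 | 3-bromo-2,2-dimethylpropanal | O=CC(C)(C)CBr | intermediate
3 | 4-bromo-1-methoxy-3,3-dimethylbut-1-ene (E drawn) | CO/C=C/C(C)(C)CBr | intermediate
4 | ethyl 2-(2-methyl-1,3-dioxolan-2-yl)acetate | CCOC(=O)CC1(C)OCCO1 | starting material
5 | 2-(2-methyl-1,3-dioxolan-2-yl)acetaldehyde | O=CCC1(C)OCCO1 | intermediate
6 | (4-methoxy-2,2-dimethylbut-3-en-1-yl)magnesium bromide | CO/C=C/C(C)(C)C[Mg]Br | intermediate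
7 | (4-methoxy-2,2-dimethylbut-3-en-1-yl)titanium triisopropoxide | CO/C=C/C(C)(C)C[Ti](OC(C)C)(OC(C)C)OC(C)C | intermediate
8 | (2S)-6-methoxy-4,4-dimethyl-1-(2-methyl-1,3-dioxolan-2-yl)hex-5-en-2-ol (formed as its titanium alkoxide) | O[C@@H](CC(C)(C)/C=C/OC)CC1(C)OCCO1 | intermediate
9 | (5S)-5-hydroxy-3,3-dimethyl-7-oxooctanal | O[C@@H](CC(C)(C)CC=O)CC(C)=O | intermediate
10 | (4R)-4-hydroxy-2,6,6-trimethylcyclohex-1-ene-1-carbaldehyde | O[C@@H]1CC(C)=C(C=O)C(C)(C)C1 | intermediate
11 | (1R)-4-ethynyl-3,5,5-trimethylcyclohex-3-en-1-ol | O[C@@H]1CC(C)=C(C#C)C(C)(C)C1 | intermediate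
12 | ethyl but-2-ynoate | CC#CC(=O)OCC | starting material
13 | ethyl (2E)-5-[(4R)-4-hydroxy-2,6,6-trimethylcyclohex-1-en-1-yl]-3-methylpent-2-en-4-ynoate | CCOC(=O)/C=C(C)/C#CC1=C(C)C[C@@H](O)CC1(C)C | intermediate
14 | (2E)-5-[(4R)-4-hydroxy-2,6,6-trimethylcyclohex-1-en-1-yl]-3-methylpent-2-en-4-yn-1-ol | OC/C=C(C)/C#CC1=C(C)C[C@@H](O)CC1(C)C | intermediate
15 | (2E)-5-[(4R)-4-hydroxy-2,6,6-trimethylcyclohex-1-en-1-yl]-3-methylpent-2-en-4-ynal | O=C/C=C(C)/C#CC1=C(C)C[C@@H](O)CC1(C)C | intermediate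
16 | (1R)-3,5,5-trimethyl-4-[(3E)-3-methyl-5-oxopent-3-en-1-yn-1-yl]cyclohex-3-en-1-yl acetate | CC(=O)O[C@@H]1CC(C)=C(C#C/C(C)=C/C=O)C(C)(C)C1 | intermediate
17 | (1R)-4-[(3E,5E)-6-iodo-3-methylhexa-3,5-dien-1-yn-1-yl]-3,5,5-trimethylcyclohex-3-en-1-yl acetate | CC(=O)O[C@@H]1CC(C)=C(C#C/C(C)=C/C=C/I)C(C)(C)C1 | intermediate
18 | (1R)-4-(hydroxymethyl)-3,5,5-trimethylcyclohex-3-en-1-ol | OCC1=C(C)C[C@@H](O)CC1(C)C | intermediate
19 | (1R,3S,6R)-6-(hydroxymethyl)-1,5,5-trimethyl-7-oxabicyclo[4.1.0]heptan-3-ol | OC[C@@]12O[C@]1(C)C[C@@H](O)CC2(C)C | intermediate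
20 | (1S,4S,6R)-4-hydroxy-2,2,6-trimethyl-7-oxabicyclo[4.1.0]heptane-1-carbaldehyde | O=C[C@@]12O[C@]1(C)C[C@@H](O)CC2(C)C | intermediate
21 | (1R,3S,6R)-6-ethynyl-1,5,5-trimethyl-7-oxabicyclo[4.1.0]heptan-3-ol | C#C[C@@]12O[C@]1(C)C[C@@H](O)CC2(C)C | intermediate
22 | (1R,3S,6S)-1,5,5-trimethyl-6-[(E)-2-(tributylstannyl)ethenyl]-7-oxabicyclo[4.1.0]heptan-3-ol | CCCC[Sn](CCCC)(CCCC)/C=C/[C@@]12O[C@]1(C)C[C@@H](O)CC2(C)C | intermediate
23 | propiolic acid | OC(=O)C#C | starting material
24 | (E)-2,3-dibromoprop-2-enoic acid | OC(=O)/C(Br)=C\Br | intermediate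
25 | (E)-3-methylpent-2-en-4-yn-1-ol | C#C/C(C)=C/CO | starting material
26 | (E)-3-methylpent-2-en-4-ynal | C#C/C(C)=C/C=O | intermediate
27 | 4,4,5,5-tetramethyl-2-[(1E,3E)-4-methylhexa-1,3-dien-5-yn-1-yl]-1,3,2-dioxaborolane | C#C/C(C)=C/C=C/B1OC(C)(C)C(C)(C)O1 | intermediate
28 | (2E,6E,8E)-2-bromo-6-methyl-9-(4,4,5,5-tetramethyl-1,3,2-dioxaborolan-2-yl)nona-2,6,8-trien-4-ynoic acid | OC(=O)/C(Br)=C\C#C/C(C)=C/C=C/B1OC(C)(C)C(C)(C)O1 | intermediate
29 | (5Z)-3-bromo-5-[(2E,4E)-2-methyl-5-(4,4,5,5-tetramethyl-1,3,2-dioxaborolan-2-yl)penta-2,4-dien-1-ylidene]furan-2(5H)-one | CC1(C)OB(/C=C/C=C(C)/C=C2C=C(Br)C(=O)O/2)OC1(C)C | intermediate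
30 | (5Z)-3-[(E)-2-[(1S,4S,6R)-4-hydroxy-2,2,6-trimethyl-7-oxabicyclo[4.1.0]heptan-1-yl]ethenyl]-5-[(2E,4E)-2-methyl-5-(4,4,5,5-tetramethyl-1,3,2-dioxaborolan-2-yl)penta-2,4-dien-1-ylidene]furan-2(5H)-one | CC1(C)OB(/C=C/C=C(C)/C=C2C=C(/C=C/[C@@]34O[C@]3(C)C[C@@H](O)CC4(C)C)C(=O)O/2)OC1(C)C | intermediate
31 | pyrrhoxanthin, (3S,5R,6S,3'R) | CC(=O)O[C@@H]1CC(C)=C(C#C/C(C)=C/C=C/C=C/C=C(C)/C=C2C=C(/C=C/[C@@]34O[C@]3(C)C[C@@H](O)CC4(C)C)C(=O)O/2)C(C)(C)C1 | target

**Step count.** Total: 21 steps. Longest linear sequence: 10 steps (1, 2, 4, 11, 12, 13, 14, 15, 20, 21; the ring A branch 1, 2, 4, 5–10, 21 is equally long).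

**Steps most likely to fail**

Step 4. The neopentyl group may transfer sluggishly or with incomplete facial control from titanium. In the second stage the β-hydroxy ketone may eliminate, or the ketone enamine may attack the aldehyde instead. The fallback separates the two bond formations and replaces carbonyl addition by a 1,2-metallate rearrangement; it sets out from 3 and 4 and returns at 10. Copper-catalysed borylation of 3 (B2pin2, CuI, PPh3, LiOt-Bu, DMF) would give 2-(4-methoxy-2,2-dimethylbut-3-en-1-yl)-4,4,5,5-tetramethyl-1,3,2-dioxaborolane F1. LiAlH4 reduction of 4 would give 2-(2-methyl-1,3-dioxolan-2-yl)ethan-1-ol F2, which i-Pr2NCOCl/Et3N would convert into 2-(2-methyl-1,3-dioxolan-2-yl)ethyl N,N-diisopropylcarbamate F3. Enantioselective lithiation of F3 (s-BuLi, (−)-sparteine, Et2O, −78 °C), borylation with F1 and 1,2-migration (MgBr2, MeOH, reflux) would give 2-[(2S)-6-methoxy-4,4-dimethyl-1-(2-methyl-1,3-dioxolan-2-yl)hex-5-en-2-yl]-4,4,5,5-tetramethyl-1,3,2-dioxaborolane F4. Oxidation of F4 (NaOH, H2O2) would give 8, now isolated. Treatment of 8 with AcOH/H2O and then piperidinium acetate in toluene at 60 °C would close the ring to 10.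

Step 19. Coupling may also occur at the α-bromide, the acid may close 6-endo to a pyranone, and the alkyne may homocouple. The fallback separates coupling from lactonisation; it sets out from 24 and 27 and returns at 29. Isobutene with catalytic H2SO4 would convert 24 into tert-butyl (E)-2,3-dibromoprop-2-enoate F5. Sonogashira coupling of F5 with 27 (PdCl2(PPh3)2, CuI, i-Pr2NH, THF, 0 °C) would give tert-butyl (2E,6E,8E)-2-bromo-6-methyl-9-(4,4,5,5-tetramethyl-1,3,2-dioxaborolan-2-yl)nona-2,6,8-trien-4-ynoate F6. Trifluoroacetic acid in CH2Cl2 would release acid 28, now isolated. AgNO3 (10 mol%) in acetone would then effect the 5-exo-dig lactonisation to 29.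

Step 21. The boronate may protodeboronate, the aqueous base may open the ylidenebutenolide or cleave the acetate, and the polyene may scramble E/Z. The fallback closes the chain by a Wittig olefination one double bond further on; it sets out from 16, 24, 25 and 22 and returns at 31. Formylmethylenetriphenylphosphorane (toluene, 60 °C) would extend 16 to (1R)-3,5,5-trimethyl-4-[(3E,5E)-3-methyl-7-oxohepta-3,5-dien-1-yn-1-yl]cyclohex-3-en-1-yl acetate F7. Coupling and lactonisation of 24 with 25 under the conditions of step 19 would give (5Z)-3-bromo-5-[(2E)-4-hydroxy-2-methylbut-2-en-1-ylidene]furan-2(5H)-one F8. Stille coupling of F8 with 22 under the conditions of step 20 would give (5Z)-3-[(E)-2-[(1S,4S,6R)-4-hydroxy-2,2,6-trimethyl-7-oxabicyclo[4.1.0]heptan-1-yl]ethenyl]-5-[(2E)-4-hydroxy-2-methylbut-2-en-1-ylidene]furan-2(5H)-one F9. Triphenylphosphine hydrobromide (MeOH/CH2Cl2) would convert F9 into the allylic triphenylphosphonium bromide F10. Wittig reaction of F10 with F7 (NaOMe, CH2Cl2, −30 °C), followed by iodine-catalysed equilibration of the new double bond to E, would give 31.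

**Further compounds**

F1 | step 4 | 2-(4-methoxy-2,2-dimethylbut-3-en-1-yl)-4,4,5,5-tetramethyl-1,3,2-dioxaborolane | CO/C=C/C(C)(C)CB1OC(C)(C)C(C)(C)O1
F2 | step 4 | 2-(2-methyl-1,3-dioxolan-2-yl)ethan-1-ol | OCCC1(C)OCCO1
F3 | step 4 | 2-(2-methyl-1,3-dioxolan-2-yl)ethyl N,N-diisopropylcarbamate | CC(C)N(C(C)C)C(=O)OCCC1(C)OCCO1
F4 | step 4 | 2-[(2S)-6-methoxy-4,4-dimethyl-1-(2-methyl-1,3-dioxolan-2-yl)hex-5-en-2-yl]-4,4,5,5-tetramethyl-1,3,2-dioxaborolane | CC1(C)OB(OC1(C)C)[C@@H](CC(C)(C)/C=C/OC)CC1(C)OCCO1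
F5 | step 19 | tert-butyl (E)-2,3-dibromoprop-2-enoate | CC(C)(C)OC(=O)/C(Br)=C\Br
F6 | step 19 | tert-butyl (2E,6E,8E)-2-bromo-6-methyl-9-(4,4,5,5-tetramethyl-1,3,2-dioxaborolan-2-yl)nona-2,6,8-trien-4-ynoate | CC(C)(C)OC(=O)/C(Br)=C\C#C/C(C)=C/C=C/B1OC(C)(C)C(C)(C)O1
F7 | step 21 | (1R)-3,5,5-trimethyl-4-[(3E,5E)-3-methyl-7-oxohepta-3,5-dien-1-yn-1-yl]cyclohex-3-en-1-yl acetate | CC(=O)O[C@@H]1CC(C)=C(C#C/C(C)=C/C=C/C=O)C(C)(C)C1
F8 | step 21 | (5Z)-3-bromo-5-[(2E)-4-hydroxy-2-methylbut-2-en-1-ylidene]furan-2(5H)-one | OC/C=C(C)/C=C1C=C(Br)C(=O)O/1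
F9 | step 21 | (5Z)-3-[(E)-2-[(1S,4S,6R)-4-hydroxy-2,2,6-trimethyl-7-oxabicyclo[4.1.0]heptan-1-yl]ethenyl]-5-[(2E)-4-hydroxy-2-methylbut-2-en-1-ylidene]furan-2(5H)-one | OC/C=C(C)/C=C1C=C(/C=C/[C@@]23O[C@]2(C)C[C@@H](O)CC3(C)C)C(=O)O/1
F10 | step 21 | [(2E)-4-[(2Z)-4-[(E)-2-[(1S,4S,6R)-4-hydroxy-2,2,6-trimethyl-7-oxabicyclo[4.1.0]heptan-1-yl]ethenyl]-5-oxofuran-2(5H)-ylidene]-3-methylbut-2-en-1-yl]triphenylphosphonium bromide | [Br-].c1ccc(cc1)[P+](C/C=C(C)/C=C1C=C(/C=C/[C@@]23O[C@]2(C)C[C@@H](O)CC3(C)C)C(=O)O/1)(c1ccccc1)c1ccccc1
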